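**The question.** A small charge of free catalyst, c(free catalyst) = 1.4 mM, has to turn 0.68 M of solid substrate into target, and none of that solid is in solution at the start, so I asked whether more catalyst can speed a flask that may be waiting on the solid.

in all of them: solid substrate 0.68 M; free catalyst 1.4 mM
- eta: partner 0.884 M; impurity 0.67 mM; run made earlier
- epsilon: partner 0.884 M; impurity 1.5 mM; run made earlier
- theta: partner 0.44 M; impurity 1 mM; run made earlier
- flask: partner 0.884 M; impurity 1.0 mM

| run | time / min | target / % |
|---|---|---|
| eta | 5.00 | 69.7 |
| eta | 10.0 | 100.5 |
| eta | 15.0 | 99.7 |
| eta | 20.0 | 100.1 |
| epsilon | 1.50 | 16.8 |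
| epsilon | 4.00 | 37.4 |
| epsilon | 8.00 | 63.2 |
| epsilon | 20.0 | 99.8 |
| theta | 2.50 | 28.4 |
| theta | 8.00 | 58.1 |
| theta | 12.0 | 63.0 |
| theta | 20.0 | 64.6 |

(each reading ± 0.3 percentage points)

- as a solid, counted per litre of solution: solid substrate
- the analysis behind the earlier runs scatters by 0.3 percentage points, standard deviation
- steps thought possible: starting material + free catalyst -> catalyst intermediate A; catalyst intermediate B -> free catalyst + target; free catalyst + impurity -> spent catalyst; solid substrate <-> starting material; partner + catalyst intermediate A <-> catalyst intermediate B
- at the start none of the solid substrate is in solution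
- what has only dissolved of solid substrate counts as not reacted
- no earlier run changes the charge of free catalyst; that part of a forecast is a guess

* factor on the rate of making target when 5.0% of the solid substrate are converted (what has only dissolved counts as not reacted) if free catalyst is charged twice over
* factor on the rate when 5.0% of the solid substrate are converted (what has only dissolved counts as not reacted) if free catalyst is charged at 8.0 mM instead

**The ceiling.** The eta run, with the least impurity, made target at a mean 0.0948 M min⁻¹ over its first 5.00 min. I took this reading as the supply ceiling: the rate at which solid substrate enters solution, which I assumed more catalyst does not lift if dissolution is the rate-limiting step.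

**Two ways.** The question concerns the first moments of the flask, so I needed a rate from the first moments of a run, and I ran a straight line back through the first two mean rates of two runs. The theta run gave 0.0899 M min⁻¹ and the epsilon run 0.0837 M min⁻¹, so the ceiling stood 1.05 or 1.13 times above them. They part, and I distrusted epsilon, whose impurity exceeds the flask's, while theta carries the flask's impurity, though only half its partner. At the theta rate the flask should reach 5.0% within about 0.378 min, and I expected a factor near 1.05 there for either charge, with 1.13 as my upper guess.

**The forecast.** The forecast, higher than my figure, gave 1.3 and 1.6, reasoning that “supply by dissolution is partly limiting”.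

**The flask.** The simulation gave 1.07 for twice the catalyst and 1.08 for 8.0 mM, with the flask making target at 0.0907 M min⁻¹ at 0.389 min.

    starting material + free catalyst → catalyst intermediate A (k = 1100 M⁻¹ s⁻¹)
    catalyst intermediate B → free catalyst + target (k = 7.10 s⁻¹)
    free catalyst + impurity → spent catalyst (k = 79.0 M⁻¹ s⁻¹)
    solid substrate ⇌ starting material, rate k4*(cs4 - [starting material]) while solid is left; crystals form when [starting material] > cs4 (solubility = 0.440 M, k = 0.00370 s⁻¹)
    partner + catalyst intermediate A ⇌ catalyst intermediate B (K = 3.40 M⁻¹, k = 20.0 M⁻¹ s⁻¹)

**The solid.** Drawn down at the ceiling, the flask's solid substrate should stand at 65.1% after 2.50 min, and the flask held 64.8%.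

(The readings were generated by integration from invented constants; the scatter is artificial.)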